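A small charge of L, 11 mM, stood against 4.5 mM of J in the flask, with E at 1.2 M.

| setting | alder | cedar | elm | flask |
|---|---|---|---|---|
| E | 1.2 M | 1.2 M | 1.2 M | 1.2 M |
| L | 15 mM | 24 mM | 11 mM | 11 mM |
| J | 4.5 mM | 4.5 mM | 9 mM | 4.5 mM |
| remark | run made earlier | run made earlier | run made earlier |  |
| time |  |  |  | 5.0 h |

- alder (time / h: Z / %, X / %): 0.667: 3.7, 4.2; 1.33: 5.0, 9.8; 2.00: 7.9, 10.6; 3.00: 9.9, 13.6; 4.00: 12.2, 13.7; 5.00: 15.5, 13.3
- cedar (time / h: Z / %, X / %): 0.250: 1.1, 6.2; 0.833: 1.9, 11.0; 1.33: 5.3, 12.9; 2.00: 7.7, 15.9; 3.00: 9.1, 16.7; 4.00: 12.0, 18.0; 5.00: 13.6, 17.4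
- elm (time / h: Z / %, X / %): 0.417: 1.5, 0; 0.833: 5.3, 2.3; 1.33: 5.3, 2.3; 2.50: 8.2, 4.3; 5.00: 15.5, 6.5

(standard deviation of a reading: 1 percentage point)

- the numbers in the tables scatter by 1 percentage point (one standard deviation)
- a reading or a percentage of X counts all its forms, free or not

- ratio of Z to X at 8.0 min
- ratio of Z to X at 50 min
- ratio of Z to X at 5.0 h

At 1.33 h, Z read 5.0%, 5.3% and 5.3% in the alder, cedar and elm runs, but X read 9.8%, 12.9% and 2.3%. So I took J to remove its own amount of L, and X to be made in proportion to the free catalyst, c_L − c_J. The early ratio c_Z/c_X multiplied by c_L − c_J should then hold from run to run while X is still climbing. I read it at 1.33 h in the alder and elm runs, and at 0.833 h in the cedar run, where X already read 11.0%: 5.36 mM, 4.61 mM and 3.37 mM. Their mean, itself a reading that carries the scatter, is S = 4.44 mM, a selectivity factor in concentration units: the early ratio of Z to X times the free catalyst. The charges of the flask give c_L − c_J = 6.50 mM, so my own reckoning for 8.0 min was 0.684.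

The forecast, built on “the excess of L over J”, gave a lower 0.5 at 8.0 min, then 0.58 at 50 min and 1.4 at 5.0 h.

The flask gave 0.680, 0.799 and 1.23.

    L + J → G (k = 110 M⁻¹ min⁻¹)
    2 E → Q (k = 6.60 × 10⁻⁴ M⁻¹ min⁻¹)
    E ⇌ Z (K = 15.0, k = 7.10 × 10⁻⁴ min⁻¹)
    E + L ⇌ X + L, rate k4*[E]*[L] forward; the back reaction follows from the equilibrium constant (K = 0.320, k = 0.150 M⁻¹ min⁻¹)
    L + X ⇌ D, settled at all times (K = 1.40 M⁻¹)

At 0.500 h the flask held J at 0% of its charge, while the catalyst charged stood as L 56.6%, G 40.9% and D 2.52%. The neighbour flask has 0.019 M of L and the same J, so S gives 0.306 at 8.0 min, and that neighbour flask gave 0.333.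

The earlier runs and the new flask are simulated on assumed constants; the scatter is artificial.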